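**Retrosynthetic overview**

1. Numbering: C1 = ring ketone, C2H=C3(CH3), C4H, C5H, C6(CH3)2, C7H(O-methacryloyl), C8H2, C9H(O-isobutyryl), C10(CH3), C11H. The cyclobutane is C4–C5–C11–C10 and the seven-membered ring is C5–C6–C7–C8–C9–C10–C11.
2. Enabling feature: ketone C1 sits next to C11, and C11 carries the quaternary cyclobutane carbon C10, which is the retron of a semipinacol 1,2-shift. Moving C10 back from C11 to C1 turns the bicyclo[3.1.1]heptenone into a 1-oxynorborn-2-ene with a leaving group on C11. The same move widens the seven-membered ring to the eight-membered ring C1–C11–C5–C6–C7–C8–C9–C10.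
3. That norbornene has no four-membered ring and is a Diels–Alder adduct. The diene is a 5,5-disubstituted 1-silyloxycyclopentadiene (C1–C4, C10) and the dienophile an (E)-nitroalkene C5=C11, tied together through C9–C8–C7–C6.
4. Open-chain precursor: C9–C10 by Mukaiyama aldol of 3-methylcyclopentenone with a C5–C9 aldehyde, the C10 methyl by chelate-controlled alkylation, C6–C7 by enantioselective reverse prenylation, and C11–N by alkene nitration.
5. Ring order: cyclopentenone (bought) → norbornene and carbocycle C4–C5–C6–C7–C8–C9–C10 (step 9) → cyclobutane, cyclohexenone and the seven-membered ring C5–C11 in one event (step 11) → C7 ester.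

Key step: step 11

Assumption: in step 1 the SEGPHOS enantiomer that delivers the 3R carbinol is used; if the sense of induction is opposite, its antipode is taken.

**Step 1**
Reactants: 1 3-[(tert-butyldimethylsilyl)oxy]propan-1-ol; 2 3-methylbuta-1,2-diene
Product: 4 (3R)-1-[(tert-butyldimethylsilyl)oxy]-4,4-dimethylhex-5-en-3-ol, via 3-[(tert-butyldimethylsilyl)oxy]propanal 3 (not isolated)
Conditions: [Ir(cod)Cl]2 (2.5 mol%), SEGPHOS (5 mol%), 3-nitrobenzoic acid (10 mol%), allyl acetate (10 mol%), Cs2CO3 (20 mol%), PhMe, 60 °C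
Reagents that add atoms: none
Why: In this iridium-catalysed transfer-hydrogenative carbonyl reverse prenylation, dehydrogenation of 1 gives aldehyde 3 and a 1,1-dimethylallyl-iridium species that adds through a closed chair transition state, forming C6–C7 and setting C7 (R) under control of the chiral bisphosphine.

**Step 2**
Reactants: 4 (3R)-1-[(tert-butyldimethylsilyl)oxy]-4,4-dimethylhex-5-en-3-ol
Product: 5 (4R)-4,6-bis[(tert-butyldimethylsilyl)oxy]-3,3-dimethylhex-1-ene
Conditions: TBSOTf, 2,6-lutidine, CH2Cl2, 0 °C → rt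
Reagents that add atoms: tert-butyldimethylsilyl triflate CC(C)(C)[Si](C)(C)OS(=O)(=O)C(F)(F)F
Why: This is a standard silylation, and the silyl triflate is reactive enough for the neopentylic secondary alcohol without touching C7.

**Step 3**
Reactants: 5 (4R)-4,6-bis[(tert-butyldimethylsilyl)oxy]-3,3-dimethylhex-1-ene
Product: 6 (3R)-3-[(tert-butyldimethylsilyl)oxy]-4,4-dimethylhex-5-en-1-ol
Conditions: camphorsulfonic acid (10 mol%), MeOH/CH2Cl2, 0 °C
Reagents that add atoms: none
Why: Acid-catalysed methanolysis should remove only the primary silyl ether, because the secondary one is shielded by the adjacent quaternary carbon.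

**Step 4**
Reactants: 6 (3R)-3-[(tert-butyldimethylsilyl)oxy]-4,4-dimethylhex-5-en-1-ol
Product: 7 (3R)-3-[(tert-butyldimethylsilyl)oxy]-4,4-dimethylhex-5-enal
Conditions: Dess–Martin periodinane, CH2Cl2, 0 °C → rt
Reagents that add atoms: none
Why: Dess–Martin oxidation stops at the aldehyde under neutral conditions, so the beta-silyloxy group is not eliminated.

**Step 5**
Reactants: 8 3-methylcyclopent-2-en-1-one
Product: 10 trimethyl[(4-methylcyclopenta-1,3-dien-2-yl)oxy]silane, via lithium dienolate 9 (not isolated)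
Conditions: LDA, THF, −78 °C; TMSCl, −78 → 0 °C; cold pentane work-up, used at once
Reagents that add atoms: chlorotrimethylsilane C[Si](C)(C)Cl
Why: Kinetic deprotonation of the enone at the alpha' carbon (the future C10) followed by O-silylation gives the cross-conjugated silyl dienol ether, which is kept cold to suppress 1,5-hydrogen shift and dimerisation.

**Step 6**
Reactants: 7 (3R)-3-[(tert-butyldimethylsilyl)oxy]-4,4-dimethylhex-5-enal; 10 trimethyl[(4-methylcyclopenta-1,3-dien-2-yl)oxy]silane
Product: 12 5-[(1R,3R)-3-[(tert-butyldimethylsilyl)oxy]-1-hydroxy-4,4-dimethylhex-5-en-1-yl]-3-methylcyclopent-2-en-1-one (both epimers at the ring carbon), via difluoroboryl aldolate 11 (not isolated)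
Conditions: BF3·OEt2 (1.1 equiv), CH2Cl2, −78 °C; aqueous work-up
Reagents that add atoms: none
Why: In this Mukaiyama aldol through an open transition state, the polar 1,3-induction model for beta-oxygenated aldehydes predicts the 1,3-anti relation between C7–O and the new C9–O (C9 = R), while the configuration at C10 is irrelevant because it is erased in step 7.

**Step 7**
Reactants: 12 5-[(1R,3R)-3-[(tert-butyldimethylsilyl)oxy]-1-hydroxy-4,4-dimethylhex-5-en-1-yl]-3-methylcyclopent-2-en-1-one
Product: 15 (1R,3R)-3-[(tert-butyldimethylsilyl)oxy]-1-[(1S)-1,4-dimethyl-2-oxocyclopent-3-en-1-yl]-4,4-dimethylhex-5-en-1-yl 2-methylpropanoate, via dilithio aldolate dianion 13 (not isolated), via lithium alkoxide 14 (not isolated)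
Conditions: LDA (2.3 equiv), THF, −78 → −40 °C; MeI, DMPU, −78 → −40 °C; isobutyryl chloride, −78 → 0 °C
Reagents that add atoms: iodomethane CI; 2-methylpropanoyl chloride CC(C)C(=O)Cl
Why: In this Fráter–Seebach-type alkylation of an aldolate dianion, the lithium chelate between the C9 alkoxide and the enolate oxygen exposes the enolate face opposite the C8 chain, so the methyl group enters anti to C9–O and sets the quaternary C10, and acylating the alkoxide in the same flask installs the isobutyrate and blocks retro-aldol cleavage.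

**Step 8**
Reactants: 15 (1R,3R)-3-[(tert-butyldimethylsilyl)oxy]-1-[(1S)-1,4-dimethyl-2-oxocyclopent-3-en-1-yl]-4,4-dimethylhex-5-en-1-yl 2-methylpropanoate
Product: 16 (1R,3R,5E)-3-[(tert-butyldimethylsilyl)oxy]-1-[(1S)-1,4-dimethyl-2-oxocyclopent-3-en-1-yl]-4,4-dimethyl-6-nitrohex-5-en-1-yl 2-methylpropanoate
Conditions: AgNO2 (3 equiv), TEMPO (0.4 equiv), 4 Å MS, ClCH2CH2Cl, 70 °C
Reagents that add atoms: silver nitrite [Ag+].[O-]N=O
Why: In this radical nitration of a terminal alkene, NO2 adds to the CH2 terminus (C11) and TEMPO-assisted hydrogen loss should give the (E)-nitroalkene, while the electron-poor trisubstituted enone double bond is not attacked.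

**Step 9**
Reactants: 16 (1R,3R,5E)-3-[(tert-butyldimethylsilyl)oxy]-1-[(1S)-1,4-dimethyl-2-oxocyclopent-3-en-1-yl]-4,4-dimethyl-6-nitrohex-5-en-1-yl 2-methylpropanoate
Product: 18 endo-nitro cycloadduct (tricyclic 1-triethylsilyloxynorbornene; full description in the compound list), via silyloxycyclopentadiene 17 (not isolated)
Conditions: TESOTf, Et3N, CH2Cl2 (0.005 M), −20 °C → rt
Reagents that add atoms: triethylsilyl triflate CC[Si](CC)(CC)OS(=O)(=O)C(F)(F)F
Why: Soft enolisation of the alpha'-blocked enone through C4–H gives the 5,5-disubstituted 1-silyloxycyclopentadiene 17, whose quaternary C10 rules out a 1,5-hydrogen shift, and its intramolecular normal-demand Diels–Alder reaction joins the most nucleophilic terminus C4 to C5 and the oxygen-bearing C1 to the nitro-bearing C11 (ortho rule), with the chain on C10 dictating the diene face and holding C6 exo so that the E geometry places NO2 endo and C1, C4, C5 and C11 all follow from C10.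

**Step 10**
Reactants: 18 endo-nitro cycloadduct
Product: 19 endo-amine (same tricycle with NH2 in place of NO2)
Conditions: Zn dust, AcOH, THF, 0 °C → rt
Reagents that add atoms: none
Why: Dissolving-metal reduction of the aliphatic nitro group takes place at nitrogen only, so C11 keeps its endo configuration, and the acidic medium excludes nitronate formation, epimerisation and retro-Henry cleavage while the alkene, the ester and both silyl ethers survive.

**Step 11**
Reactants: 19 endo-amine
Product: 21 (4R,5S,7R,9R,10R,11R)-7-[(tert-butyldimethylsilyl)oxy]-9-(2-methylpropanoyloxy)longipin-2-en-1-one, via endo-diazonium acetate 20 (not isolated)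
Conditions: NaNO2, AcOH/H2O 4:1, 0 °C
Reagents that add atoms: none
Why: Proposed new method: nitrosation of the endo amine gives diazonium ion 20, and as N2 leaves from the endo face the C1–C10 bond, which lies antiperiplanar to C11–N (dihedral angle about 155°), migrates to C11 while the silyloxy oxygen and the C2=C3 double bond stabilise the charge growing at C1; loss of the silyl group to water then gives the conjugated ketone. The closest known reaction types are the Tiffeneau–Demjanov/semipinacol deamination of rigid vicinal amino alcohols, where the bond antiperiplanar to the diazonium group migrates, and ring-contracting semipinacol shifts of 2-substituted cyclopentanols to cyclobutyl carbonyl compounds; new here is its use on a bridgehead norbornenol to climb in strain to a bicyclo[3.1.1]heptenone, paid for by loss of N2 and formation of the enone. No ring is closed from an open chain: the single 1,2-shift contracts the eight-membered ring C1–C11–C5–C6–C7–C8–C9–C10 to the seven-membered ring C5–C6–C7–C8–C9–C10–C11, contracts the cyclopentane C1–C11–C5–C4–C10 to the cyclobutane C4–C5–C11–C10, and expands the cyclopentene C1–C2–C3–C4–C10 to the cyclohexenone C1–C2–C3–C4–C10–C11. C11 is the only stereocentre that changes and is set by inversion (backside entry of C10), C10 migrates with retention, and C4, C5, C7 and C9 are untouched. The selectivity needed is migration of C10 rather than of the vinylic C2, a hydride shift or solvent capture, and the endo nitrogen fixed in step 9 secures it because it holds C1–C2 synclinal (about 50°) to the leaving group and leaves no bond on C5 antiperiplanar to it.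

**Step 12**
Reactants: 21 (4R,5S,7R,9R,10R,11R)-7-[(tert-butyldimethylsilyl)oxy]-9-(2-methylpropanoyloxy)longipin-2-en-1-one
Product: 22 (4R,5S,7R,9R,10R,11R)-7-hydroxy-9-(2-methylpropanoyloxy)longipin-2-en-1-one
Conditions: HF·pyridine, THF, 0 °C → rt
Reagents that add atoms: none
Why: Acidic fluoride desilylation avoids basic conditions, and the trans-1,3 arrangement of the C7 and C9 oxygens disfavours acyl migration.

**Step 13**
Reactants: 22 (4R,5S,7R,9R,10R,11R)-7-hydroxy-9-(2-methylpropanoyloxy)longipin-2-en-1-one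
Product: 23 (4R,5S,7R,9R,10R,11R)-9-(2-methylpropanoyloxy)-7-(2-methylprop-2-enoyloxy)longipin-2-en-1-one (CNP0214356.1)
Conditions: methacryloyl chloride, Et3N, DMAP (cat.), BHT (trace), CH2Cl2, 0 °C → rt
Reagents that add atoms: 2-methylprop-2-enoyl chloride C=C(C)C(=O)Cl
Why: DMAP-catalysed acylation of the one free, neopentylic alcohol proceeds with retention at C7, and the polymerisable, dienophilic methacrylate is introduced last.

**Compound list**

1 | 3-[(tert-butyldimethylsilyl)oxy]propan-1-ol | CC(C)(C)[Si](C)(C)OCCCO | starting material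
2 | 3-methylbuta-1,2-diene (1,1-dimethylallene) | CC(C)=C=C | starting material
3 | 3-[(tert-butyldimethylsilyl)oxy]propanal | CC(C)(C)[Si](C)(C)OCCC=O | intermediate
4 | (3R)-1-[(tert-butyldimethylsilyl)oxy]-4,4-dimethylhex-5-en-3-ol | C=CC(C)(C)[C@H](O)CCO[Si](C)(C)C(C)(C)C | intermediate
5 | (4R)-4,6-bis[(tert-butyldimethylsilyl)oxy]-3,3-dimethylhex-1-ene | C=CC(C)(C)[C@H](O[Si](C)(C)C(C)(C)C)CCO[Si](C)(C)C(C)(C)C | intermediate
6 | (3R)-3-[(tert-butyldimethylsilyl)oxy]-4,4-dimethylhex-5-en-1-ol | C=CC(C)(C)[C@H](O[Si](C)(C)C(C)(C)C)CCO | intermediate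
7 | (3R)-3-[(tert-butyldimethylsilyl)oxy]-4,4-dimethylhex-5-enal | C=CC(C)(C)[C@H](O[Si](C)(C)C(C)(C)C)CC=O | intermediate
8 | 3-methylcyclopent-2-en-1-one | CC1=CC(=O)CC1 | starting material
9 | lithium 4-methylcyclopenta-1,3-dien-2-olate (cross-conjugated dienolate of 8) | CC1=CC([O-])=CC1.[Li+] | intermediate
10 | trimethyl[(4-methylcyclopenta-1,3-dien-2-yl)oxy]silane | CC1=CC(O[Si](C)(C)C)=CC1 | intermediate
11 | difluoroboryl aldolate of 12 (C9–O–BF2) | C=CC(C)(C)[C@H](O[Si](C)(C)C(C)(C)C)C[C@@H](OB(F)F)C1CC(C)=CC1=O | intermediate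
12 | 5-[(1R,3R)-3-[(tert-butyldimethylsilyl)oxy]-1-hydroxy-4,4-dimethylhex-5-en-1-yl]-3-methylcyclopent-2-en-1-one, both epimers at ring C5 (= C10) | C=CC(C)(C)[C@H](O[Si](C)(C)C(C)(C)C)C[C@@H](O)C1CC(C)=CC1=O | intermediate
13 | dilithium alkoxide-enolate (aldolate dianion) of 12 | C=CC(C)(C)[C@H](O[Si](C)(C)C(C)(C)C)C[C@@H]([O-])C1=C([O-])C=C(C)C1.[Li+].[Li+] | intermediate
14 | lithium (1R,3R)-3-[(tert-butyldimethylsilyl)oxy]-1-[(1S)-1,4-dimethyl-2-oxocyclopent-3-en-1-yl]-4,4-dimethylhex-5-en-1-olate | C=CC(C)(C)[C@H](O[Si](C)(C)C(C)(C)C)C[C@@H]([O-])[C@]1(C)CC(C)=CC1=O.[Li+] | intermediate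
15 | (1R,3R)-3-[(tert-butyldimethylsilyl)oxy]-1-[(1S)-1,4-dimethyl-2-oxocyclopent-3-en-1-yl]-4,4-dimethylhex-5-en-1-yl 2-methylpropanoate | C=CC(C)(C)[C@H](O[Si](C)(C)C(C)(C)C)C[C@@H](OC(=O)C(C)C)[C@]1(C)CC(C)=CC1=O | intermediate
16 | (1R,3R,5E)-3-[(tert-butyldimethylsilyl)oxy]-1-[(1S)-1,4-dimethyl-2-oxocyclopent-3-en-1-yl]-4,4-dimethyl-6-nitrohex-5-en-1-yl 2-methylpropanoate | [O-][N+](=O)/C=C/C(C)(C)[C@H](O[Si](C)(C)C(C)(C)C)C[C@@H](OC(=O)C(C)C)[C@]1(C)CC(C)=CC1=O | intermediate
17 | (1R,3R,5E)-3-[(tert-butyldimethylsilyl)oxy]-1-{(1S)-1,3-dimethyl-5-[(triethylsilyl)oxy]cyclopenta-2,4-dien-1-yl}-4,4-dimethyl-6-nitrohex-5-en-1-yl 2-methylpropanoate | [O-][N+](=O)/C=C/C(C)(C)[C@H](O[Si](C)(C)C(C)(C)C)C[C@@H](OC(=O)C(C)C)[C@]1(C)C=C(C)C=C1O[Si](CC)(CC)CC | intermediate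
18 | endo-nitro cycloadduct: norborn-2-ene with bridgeheads C1 (OSiEt3) and C4 (H), C2H=C3(CH3), saturated bridge C11H(NO2 endo)–C5H, one-carbon bridge C10(CH3); the chain C9H(O-isobutyryl, R)–C8H2–C7H(OTBS, R)–C6(CH3)2 runs from C10 (on the side of the C5–C11 bridge) to the exo position of C5 | [O-][N+](=O)[C@H]1[C@@]2(O[Si](CC)(CC)CC)C=C(C)[C@H]3[C@@H]1C(C)(C)[C@H](O[Si](C)(C)C(C)(C)C)C[C@@H](OC(=O)C(C)C)[C@@]23C | intermediate
19 | endo-amine: tricycle of 18 with NH2 (endo) on C11 | N[C@H]1[C@@]2(O[Si](CC)(CC)CC)C=C(C)[C@H]3[C@@H]1C(C)(C)[C@H](O[Si](C)(C)C(C)(C)C)C[C@@H](OC(=O)C(C)C)[C@@]23C | intermediate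
20 | endo-diazonium acetate: tricycle of 18 with N2+ (endo) on C11 | N#[N+][C@H]1[C@@]2(O[Si](CC)(CC)CC)C=C(C)[C@H]3[C@@H]1C(C)(C)[C@H](O[Si](C)(C)C(C)(C)C)C[C@@H](OC(=O)C(C)C)[C@@]23C.CC(=O)[O-] | intermediate
21 | (4R,5S,7R,9R,10R,11R)-7-[(tert-butyldimethylsilyl)oxy]-9-(2-methylpropanoyloxy)longipin-2-en-1-one | CC(C)(C)[Si](C)(C)O[C@@H]1C[C@@H](OC(=O)C(C)C)[C@@]2(C)[C@@H]3C(=O)C=C(C)[C@H]2[C@@H]3C1(C)C | intermediate
22 | (4R,5S,7R,9R,10R,11R)-7-hydroxy-9-(2-methylpropanoyloxy)longipin-2-en-1-one | O[C@@H]1C[C@@H](OC(=O)C(C)C)[C@@]2(C)[C@@H]3C(=O)C=C(C)[C@H]2[C@@H]3C1(C)C | intermediate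
23 | (4R,5S,7R,9R,10R,11R)-9-(2-methylpropanoyloxy)-7-(2-methylprop-2-enoyloxy)longipin-2-en-1-one (CNP0214356.1) | C=C(C)C(=O)O[C@@H]1C[C@@H](OC(=O)C(C)C)[C@@]2(C)[C@@H]3C(=O)C=C(C)[C@H]2[C@@H]3C1(C)C | target

Total step count: 13. Longest linear sequence: 12 (steps 1–4 and 6–13; step 5 is a one-step branch).

**Steps most likely to fail**

**Step 11 (bears the label).**
- What may go wrong: nitrogen may leave before C10 has begun to move. An open C11 cation would then form, in which the better aligned C1–C2 bond migrates or acetate or water is captured, and the cyclobutane is never made.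
- Fallback (sets out from 15, comes back at 21): the leaving group is changed to a sulfonate that cannot ionise unaided. Only the concerted, alkoxide-driven pinacol-type shift of a 2-sulfonyloxy alcohol then remains. Cross-metathesis of 15 with vinylboronic acid pinacol ester (second-generation Hoveyda–Grubbs catalyst, CH2Cl2, reflux) gives the (E)-alkenylboronate F1. TESOTf/Et3N gives the isolable silyloxycyclopentadiene boronate F2. Heating (PhMe, 110–130 °C, high dilution) gives the endo-boronate cycloadduct F3. NaBO3·4H2O (THF/H2O) oxidises the C–B bond with retention to the endo alcohol F4, and MsCl/Et3N gives the endo mesylate F5. TBAF (THF, 0 °C) then removes the bridgehead triethylsilyl group, and the mesylate antiperiplanar to C1–C10 is expelled with migration of C10 to give 21.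

**Step 9.**
- What may go wrong: enolisation may go toward the C3 methyl group, the amine may trigger oligomerisation of the nitroalkene before the diene exists, or conjugate addition at C5 may occur without closure of the C1–C11 bond.
- Fallback (sets out from 15, comes back at 18): the diene is made and isolated first and the dienophile is unveiled last. OsO4 (cat.)/NaIO4/2,6-lutidine cleaves the vinyl group of 15 to the neopentylic aldehyde F6. TESOTf/Et3N converts its enone into the silyloxycyclopentadiene aldehyde F7, whose aldehyde is neither enolisable nor a good dienophile. Henry addition of nitromethane (cat. DBU, THF, 0 °C) gives the nitro alcohol F8. Dehydration with DCC/CuCl at high dilution releases 17, which cyclises to 18.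

**Step 7.**
- What may go wrong: retro-aldol cleavage of the lithium aldolate, deprotonation at C4 instead of C10, or poor facial selectivity of the methylation.
- Fallback (sets out from 9 and 7, comes back at 15): the quaternary centre is made in the aldol event itself instead of by alkylation. Dienolate 9 is quenched with MeI to give 3,5-dimethylcyclopent-2-en-1-one F9. TMSOTf/Et3N gives the tetrasubstituted silyl dienol ether F10. Fluoride-catalysed aldol addition to 7 (tris(dimethylamino)sulfonium difluorotrimethylsilicate, THF, −78 °C) proceeds through an open transition state that gives syn aldols whatever the enolate geometry. It should deliver the silylated aldol F11 with C4 and C9–O syn, minor isomers being removed by chromatography. Citric acid/MeOH frees the tertiary-alkyl carbinol F12, and isobutyric anhydride/DMAP gives 15.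

**Further compounds**

F1 | step 11 | (1R,3R,5E)-3-[(tert-butyldimethylsilyl)oxy]-1-[(1S)-1,4-dimethyl-2-oxocyclopent-3-en-1-yl]-4,4-dimethyl-6-(4,4,5,5-tetramethyl-1,3,2-dioxaborolan-2-yl)hex-5-en-1-yl 2-methylpropanoate | CC1(C)OB(/C=C/C(C)(C)[C@H](O[Si](C)(C)C(C)(C)C)C[C@@H](OC(=O)C(C)C)[C@]2(C)CC(C)=CC2=O)OC1(C)C
F2 | step 11 | triethylsilyl dienol ether of F1 (1-silyloxycyclopentadiene) | CC1(C)OB(/C=C/C(C)(C)[C@H](O[Si](C)(C)C(C)(C)C)C[C@@H](OC(=O)C(C)C)[C@]2(C)C=C(C)C=C2O[Si](CC)(CC)CC)OC1(C)C
F3 | step 11 | endo-boronate cycloadduct (tricycle of 18 with pinacolboryl endo on C11) | CC1(C)OB(OC1(C)C)[C@H]2[C@@]3(O[Si](CC)(CC)CC)C=C(C)[C@H]4[C@@H]2C(C)(C)[C@H](O[Si](C)(C)C(C)(C)C)C[C@@H](OC(=O)C(C)C)[C@@]34C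
F4 | step 11 | endo alcohol (tricycle of 18 with OH endo on C11) | O[C@H]1[C@@]2(O[Si](CC)(CC)CC)C=C(C)[C@H]3[C@@H]1C(C)(C)[C@H](O[Si](C)(C)C(C)(C)C)C[C@@H](OC(=O)C(C)C)[C@@]23C
F5 | step 11 | endo mesylate (tricycle of 18 with OSO2CH3 endo on C11) | CS(=O)(=O)O[C@H]1[C@@]2(O[Si](CC)(CC)CC)C=C(C)[C@H]3[C@@H]1C(C)(C)[C@H](O[Si](C)(C)C(C)(C)C)C[C@@H](OC(=O)C(C)C)[C@@]23C
F6 | step 9 | (1R,3R)-3-[(tert-butyldimethylsilyl)oxy]-1-[(1S)-1,4-dimethyl-2-oxocyclopent-3-en-1-yl]-4,4-dimethyl-5-oxopentyl 2-methylpropanoate | O=CC(C)(C)[C@H](O[Si](C)(C)C(C)(C)C)C[C@@H](OC(=O)C(C)C)[C@]1(C)CC(C)=CC1=O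
F7 | step 9 | triethylsilyl dienol ether of F6 (silyloxycyclopentadiene aldehyde) | O=CC(C)(C)[C@H](O[Si](C)(C)C(C)(C)C)C[C@@H](OC(=O)C(C)C)[C@]1(C)C=C(C)C=C1O[Si](CC)(CC)CC
F8 | step 9 | nitro alcohol from F7 and nitromethane (both carbinol epimers) | [O-][N+](=O)CC(O)C(C)(C)[C@H](O[Si](C)(C)C(C)(C)C)C[C@@H](OC(=O)C(C)C)[C@]1(C)C=C(C)C=C1O[Si](CC)(CC)CC
F9 | step 7 | 3,5-dimethylcyclopent-2-en-1-one (racemic) | CC1CC(C)=CC1=O
F10 | step 7 | [(1,4-dimethylcyclopenta-1,3-dien-2-yl)oxy]trimethylsilane | CC1=C(O[Si](C)(C)C)C=C(C)C1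
F11 | step 7 | trimethylsilyl ether of F12 | C=CC(C)(C)[C@H](O[Si](C)(C)C(C)(C)C)C[C@@H](O[Si](C)(C)C)[C@]1(C)CC(C)=CC1=O
F12 | step 7 | (5S)-5-[(1R,3R)-3-[(tert-butyldimethylsilyl)oxy]-1-hydroxy-4,4-dimethylhex-5-en-1-yl]-3,5-dimethylcyclopent-2-en-1-one | C=CC(C)(C)[C@H](O[Si](C)(C)C(C)(C)C)C[C@@H](O)[C@]1(C)CC(C)=CC1=O
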